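Atom numbers used throughout follow the hexahydropyrrolo[2,3-b]indole core of the target 23: N1 (methyl), C2, C3, C3a (quaternary, prenyl), C3b, C4 (furan oxygen), C5 (furan C3′), C6 (H), C7 (Br), C7a, N8 (H), C8a (aminal H). The furan atoms are O1′, C2′ (bearing the carbinol) and C3′.

## The problem

Target 23 is a cis-fused pyrroloindoline whose benzene ring is substituted at five of its six positions: C3b carries the quaternary C3a, C4 the furan oxygen, C5 the furan carbon, C7 bromine and C7a the nitrogen N8. The hardest bond is C3b–C3a, an aryl–quaternary-carbon bond flanked by the C4 oxygen and by N8. Any route that quaternizes C3 of a preformed 4-oxygenated indole, or arylates a C3a nucleophile, has to work at the most crowded site of the molecule. The second difficulty is regiochemical: Br, H, C, O, C and N have to be placed around one ring in a fixed order. There are two stereocentres, C3a and C8a, but only C3a is independent, because the two five-membered rings can only be cis-fused. One enantioselective event at C3a therefore suffices, and it is best carried out on a small non-enolizable building block. The tertiary furyl carbinol ionizes in acid, the prenyl alkene is sensitive to acid and halonium sources, the aryl bromide to alkyllithiums and low-valent metals, and the N8–H aminal to acid and oxidants, so the aminal should appear last. The feature that opens the problem is that C7a–N8–C8a–C3a–C3b form a five-membered ring while the oxygen sits on C4, next to C3b. The benzene ring is therefore the sum of a two-carbon unit C3b≡C4–O hanging from C3a and a four-carbon unit C7a(N8)–C7(Br)–C6(H)–C5(C), that is, a 3-amino-4-bromo-6-alkynylpyridazine. The three-atom tether N8–C8a–C3a allows these two units to join in only one way.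

## Retrosynthesis

23 ⇒ 22. The C8a–H bond is cut: the aminal is taken back to the cyclic amidine 22 (C8a=N8). This keeps the only labile function out of every earlier step, and the forward hydride addition cannot give the wrong C8a epimer because only the cis ring fusion is possible.

22 ⇒ 20. The furan O1′–C2′ bond is cut to give an ortho-alkynyl aryl silyl ether. The forward step needs only fluoride: desilylation, 5-endo-dig closure of the phenoxide onto the alkyne, and release of the carbinol from its silyl ether.

20 ⇒ 18 (key disconnection). The benzene bonds C3b–C7a and C4–C5 are cut and N2 is reinserted between C7a and C5. This gives siloxyalkyne 18, in which a pyridazine is tied through the amidine N8=C8a to the pyrrolidine that carries C3a. Compared with a cut at C3a–C3b or C3a–prenyl, the crowded aryl–quaternary bond becomes an ordinary alkyne–carbon bond, and Br and the furan carbons come preinstalled on the diazine. The forward reaction has to be an intramolecular inverse-electron-demand [4+2] addition followed by loss of N2; the tether must control regiochemistry completely. 18 has one ring fewer than 20 and no substituted benzene ring.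

18 ⇒ 16. The C4–O bond is cut: the siloxyalkyne comes from the terminal alkyne of 16 by oxidation of its acetylide. It is made last among the precursors because siloxyalkynes do not survive electrophilic amide activation.

16 ⇒ 9 + 14. The amidine C8a=N8 bond is cut to give the non-enolizable lactam 9 and the aminopyridazine 14. This is the convergent step; it asks for electrophilic activation of a lactam whose carbonyl is next to a quaternary carbon.

14 ⇒ 13 ⇒ 11 + 12; 11 ⇒ 10. The C7–Br bond comes from bromination ortho to the amino group, and the C5–alkyne bond from Sonogashira coupling of the chlorodiazine 12 with the protected alkyne 11, made from 10.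

9 ⇒ 8 ⇒ 6 ⇒ 4. The alkyne is a one-carbon homologation of aldehyde 8, which comes from acid 6 and tert-butyl ester 4 without touching the quaternary centre.

4 ⇒ 2 + 3; 2 ⇒ 1. The C3a–prenyl bond is cut. Asymmetric phase-transfer alkylation of the cyclic malonamate 2 with prenyl bromide 3 sets the only independent stereocentre; 2 comes from 1 by C-acylation.

## Roads not taken

Alternative 1: This is the most obvious route. The C3a–prenyl and N1–C8a bonds are cut. The forward key step would be an enantioselective dearomative C3-prenylation and ring closure of the furo-fused tryptamine carbamate A1, with a prenyl carbonate and a chiral phosphine complex of zerovalent palladium, to give the pyrroloindoline carbamate A2. The chosen plan is better for three reasons: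
- A1 already contains the pentasubstituted arene, which would need a long linear sequence of ring substitutions.
- The quaternization takes place at C3, directly under the peri oxygen on C4, the most hindered case for this reaction type.
- Zerovalent palladium meets an aryl bromide, and linear versus branched attack of the prenyl unit must also be controlled.

Alternative 2: The C3a–C3b and N8–C8a bonds are cut. The forward key step would be an interrupted Fischer indolization of arylhydrazine A3 with the hemiaminal A4, in which a [3,3] shift forms C3a–C3b at the only free ortho position. The chosen plan is better for three reasons: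
- C3a would be created from an achiral ene-hydrazine, so the product is racemic unless a chiral acid controls a step for which control is uncertain.
- The strongly acidic medium threatens the furyl carbinol and the prenyl group.
- A3 again requires the fully substituted benzofuran to be built first, and an ortho bromine can divert the sigmatropic step.

Alternative 3: The benzene ring is cut at C3b–C4 and C5–C6 with C7–C7a. The forward key step would be a Danheiser benzannulation of ynamide A5 (from 9) with vinylketene A6 to give aminophenol A7. The chosen plan is better for three reasons: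
- The benzannulation does not close the five-membered ring, so N8–C8a needs a separate reductive step.
- N8 has to carry two removable groups, because an ynamide needs a fully substituted nitrogen.
- Bromine cannot be brought in with the ketene and would have to be introduced late, next to the prenyl alkene.

Key step: step 11

Remark on the chemistry: which antipode of the phase-transfer catalyst gives (R)-4 is not presumed; the antipode that does so is the one used.

## Route

Step 1
Reactants: 1 1-methylpyrrolidin-2-one
Product: 2 tert-butyl 1-methyl-2-oxopyrrolidine-3-carboxylate (racemic)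
Conditions: LDA (2.1 equiv), THF, −78 °C; Boc2O, −78 → 0 °C
Reagents that add atoms: di-tert-butyl dicarbonate, CC(C)(C)OC(=O)OC(=O)OC(C)(C)C
Why: Claisen-type C-acylation of the lactam enolate; the second equivalent of base takes up the more acidic β-amido ester and prevents double acylation.

Step 2
Reactants: 2 tert-butyl 1-methyl-2-oxopyrrolidine-3-carboxylate; 3 1-bromo-3-methylbut-2-ene (prenyl bromide)
Product: 4 tert-butyl (R)-1-methyl-3-(3-methylbut-2-en-1-yl)-2-oxopyrrolidine-3-carboxylate
Conditions: C2-symmetric N-spiro bis(binaphthyl)ammonium bromide with 3,4,5-trifluorophenyl groups at the 3,3′-positions (5 mol %), solid KOH, toluene, −40 °C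
Reagents that add atoms: none
Why: Asymmetric phase-transfer alkylation: the enolate of the cyclic malonamate pairs with the chiral ammonium cation, which shields one face, and prenyl bromide reacts by SN2 at its primary carbon, so the prenyl group arrives unrearranged. N-Methyl α-tert-butoxycarbonyl butyrolactams are a substrate class for which this reaction type is established; this step sets C3a.

Step 3
Reactants: 4 tert-butyl (R)-1-methyl-3-(3-methylbut-2-en-1-yl)-2-oxopyrrolidine-3-carboxylate
Product: 6 (R)-1-methyl-3-(3-methylbut-2-en-1-yl)-2-oxopyrrolidine-3-carboxylic acid, via trimethylsilyl ester 5 (not isolated)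
Conditions: Me3SiOTf, 2,6-lutidine, CH2Cl2, 0 °C; then H2O
Reagents that add atoms: none
Why: Silyl-triflate-mediated cleavage of the tert-butyl ester (loss of 2-methylpropene, then hydrolysis of the silyl ester) avoids the protic acid that would add the carboxyl group across the prenyl double bond; the quaternary centre is not touched.

Step 4
Reactants: 6 (R)-1-methyl-3-(3-methylbut-2-en-1-yl)-2-oxopyrrolidine-3-carboxylic acid
Product: 8 (S)-1-methyl-3-(3-methylbut-2-en-1-yl)-2-oxopyrrolidine-3-carbaldehyde, via acid chloride 7 (not isolated)
Conditions: 1-chloro-N,N,2-trimethylprop-1-en-1-amine, CH2Cl2, 0 °C → rt; then LiAlH(Ot-Bu)3, THF, −78 °C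
Reagents that add atoms: none
Why: Acid chloride formation under neutral conditions, then Rosenmund-type partial reduction with the hindered hydride, which stops at the aldehyde and leaves the tertiary lactam alone at −78 °C. The descriptor changes from R to S only because CHO ranks below the lactam carbonyl.

Step 5
Reactants: 8 (S)-1-methyl-3-(3-methylbut-2-en-1-yl)-2-oxopyrrolidine-3-carbaldehyde
Product: 9 (S)-3-ethynyl-1-methyl-3-(3-methylbut-2-en-1-yl)pyrrolidin-2-one
Conditions: Me3SiCHN2, LDA, THF, −78 °C → rt
Reagents that add atoms: trimethylsilyldiazomethane, C[Si](C)(C)C=[N+]=[N-]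
Why: Colvin rearrangement: lithiated trimethylsilyldiazomethane adds to the non-enolizable aldehyde, Peterson elimination and loss of N2 give an alkylidene carbene, and its 1,2-hydrogen shift gives the terminal alkyne. The aprotic medium avoids alkoxide-induced deformylation of the β-oxo amide.

Step 6
Reactants: 10 2-methylbut-3-yn-2-ol
Product: 11 triethyl[(2-methylbut-3-yn-2-yl)oxy]silane
Conditions: Et3SiCl, imidazole, DMAP (cat.), DMF, rt
Reagents that add atoms: chlorotriethylsilane, CC[Si](Cl)(CC)CC
Why: Silylation of the tertiary propargylic alcohol under nucleophilic catalysis; the triethylsilyl ether masks the carbinol through steps 7–11 and falls to fluoride in step 12.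

Step 7
Reactants: 11 triethyl[(2-methylbut-3-yn-2-yl)oxy]silane; 12 6-chloropyridazin-3-amine
Product: 13 6-[3-methyl-3-(triethylsilyloxy)but-1-yn-1-yl]pyridazin-3-amine
Conditions: PdCl2(PPh3)2 (3 mol %), CuI (6 mol %), Et3N, DMF, 80 °C
Reagents that add atoms: none
Why: Sonogashira coupling; oxidative addition into the C–Cl bond of the electron-poor diazine is easy and the free amino group does not interfere.

Step 8
Reactants: 13 6-[3-methyl-3-(triethylsilyloxy)but-1-yn-1-yl]pyridazin-3-amine
Product: 14 4-bromo-6-[3-methyl-3-(triethylsilyloxy)but-1-yn-1-yl]pyridazin-3-amine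
Conditions: NBS, MeCN, 0 °C → rt
Reagents that add atoms: N-bromosuccinimide, O=C1CCC(=O)N1Br
Why: Electrophilic aromatic bromination ortho to the amino group (C4 is the only ring position activated by NH2; C5 is meta to it). The alkyne conjugated to the diazine is too electron-poor to take up bromonium.

Step 9
Reactants: 9 (S)-3-ethynyl-1-methyl-3-(3-methylbut-2-en-1-yl)pyrrolidin-2-one; 14 4-bromo-6-[3-methyl-3-(triethylsilyloxy)but-1-yn-1-yl]pyridazin-3-amine
Product: 16 (S)-N-{4-bromo-6-[3-methyl-3-(triethylsilyloxy)but-1-yn-1-yl]pyridazin-3-yl}-3-ethynyl-1-methyl-3-(3-methylbut-2-en-1-yl)pyrrolidin-2-imine, via O-triflyl iminium triflate 15 (not isolated)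
Conditions: Tf2O, 2-fluoropyridine, CH2Cl2, −78 → 0 °C; then 14, 0 → 40 °C; aq NaHCO3
Reagents that add atoms: none
Why: Electrophilic amide activation and amidine formation: O-triflation of the non-enolizable lactam gives an iminium ion that can only be attacked at C2, and addition of the exocyclic amino group of 14 with loss of triflate gives the neutral conjugated amidine, the thermodynamic sink among possible N-adducts.

Step 10
Reactants: 16 (S)-N-{4-bromo-6-[3-methyl-3-(triethylsilyloxy)but-1-yn-1-yl]pyridazin-3-yl}-3-ethynyl-1-methyl-3-(3-methylbut-2-en-1-yl)pyrrolidin-2-imine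
Product: 18 (S)-N-{4-bromo-6-[3-methyl-3-(triethylsilyloxy)but-1-yn-1-yl]pyridazin-3-yl}-1-methyl-3-(3-methylbut-2-en-1-yl)-3-[(triisopropylsilyloxy)ethynyl]pyrrolidin-2-imine, via lithium ynolate 17 (not isolated)
Conditions: LiHMDS (3 equiv), THF, −78 °C; t-BuOOH, −78 → 0 °C; i-Pr3SiOTf, −78 °C
Reagents that add atoms: tert-butyl hydroperoxide, CC(C)(C)OO; triisopropylsilyl trifluoromethanesulfonate, CC(C)[Si](OS(=O)(=O)C(F)(F)F)(C(C)C)C(C)C
Why: Oxidation of a lithium acetylide with lithium tert-butyl peroxide (oxygen transfer with loss of tert-butoxide) gives the ynolate, which the bulky silyl triflate traps on oxygen. LiHMDS serves for both deprotonations so that no alkyllithium meets the bromodiazine.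

Step 11
Reactants: 18 (S)-N-{4-bromo-6-[3-methyl-3-(triethylsilyloxy)but-1-yn-1-yl]pyridazin-3-yl}-1-methyl-3-(3-methylbut-2-en-1-yl)-3-[(triisopropylsilyloxy)ethynyl]pyrrolidin-2-imine
Product: 20 (3aS)-7-bromo-1-methyl-3a-(3-methylbut-2-en-1-yl)-5-[3-methyl-3-(triethylsilyloxy)but-1-yn-1-yl]-4-(triisopropylsilyloxy)-1,2,3,3a-tetrahydropyrrolo[2,3-b]indole, via diazabicyclooctatriene 19 (not isolated)
Conditions: toluene (0.01 M), 110 °C, sealed tube
Reagents that add atoms: none
Why: Intramolecular inverse-electron-demand Diels–Alder reaction: the electron-rich siloxyalkyne (2π) adds across C3/C6 of the pyridazine (4π), whose C3 carries N8, to give the 2,3-diazabicyclo[2.2.2]octatriene 19, and retro-[4+2] loss of N2 leaves the benzene ring. The closest known reaction types are the intramolecular alkyne–1,2-diazine cycloaddition with N2 extrusion that gives indolines, and the cycloaddition of siloxyalkynes to 1,2-diazines. Two rings close: the five-membered ring C7a–N8=C8a–C3a–C3b through the three-atom tether during the cycloaddition, and the six-membered carbocycle by the [4+2]/retro-[4+2] pair. No new stereocentre arises: the bridgeheads of 19 become sp2 and the quaternary C3a, which has no acidic hydrogen, passes through unchanged. The selectivity needed is regiochemical and is fixed by construction, since the alkyne carbon on C3a can reach only the diazine carbon that bears N8; this places Br on C7, H on C6, the alkynyl group on C5 and oxygen on C4. The gem-disubstituted C3a holds the reacting ends close, and the E/Z isomers of the amidine interconvert on heating so that the isomer with the diazine syn to C3a is the one that reacts (Curtin–Hammett). The second alkyne is conjugated to the electron-poor diazine and cannot reach the diene, and the prenyl alkene is not electron-rich enough to compete. Loss of N2 and the gain of aromaticity make the step irreversible.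

Step 12
Reactants: 20 (3aS)-7-bromo-1-methyl-3a-(3-methylbut-2-en-1-yl)-5-[3-methyl-3-(triethylsilyloxy)but-1-yn-1-yl]-4-(triisopropylsilyloxy)-1,2,3,3a-tetrahydropyrrolo[2,3-b]indole
Product: 22 (3aS)-8,8a-didehydro form of the target (cyclic amidine C8a=N8 with the furan closed and the carbinol free), via alkynylphenol 21 (not isolated)
Conditions: Bu4NF (3 equiv), THF, 60 °C
Reagents that add atoms: none
Why: Fluoride cleaves both silyl ethers; the phenoxide adds to the neighbouring alkyne in a base-mediated 5-endo-dig cycloisomerization (the standard benzofuran synthesis from o-alkynylphenols), and protonation gives the 2-substituted furan with the free carbinol.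

Step 13
Reactants: 22 (3aS)-8,8a-didehydro form of the target
Product: 23 (3aS,8aS)-7-bromo-1-methyl-3a-(3-methylbut-2-en-1-yl)-1,2,3,3a,8,8a-hexahydropyrrolo[2,3-b]indole fused at C4–C5 to a furan (O on C4) carrying 2-hydroxypropan-2-yl at C2′ (target CNP0306513.1)
Conditions: AlH3·NMe2Et (3 equiv), THF, 0 °C → rt; aq potassium sodium tartrate
Reagents that add atoms: none
Why: Hydride reduction of the cyclic N-aryl amidine to the aminal: alane bound to N8 delivers hydride to C8a, and because the two five-membered rings can only be cis-fused, hydrogen must enter on the face of the prenyl group, so C3a fixes C8a as S. At room temperature the aryl bromide, the alkene and the furan should not be reduced.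

## Compound list

1 | 1-methylpyrrolidin-2-one | CN1CCCC1=O | starting material
2 | tert-butyl 1-methyl-2-oxopyrrolidine-3-carboxylate (racemic) | CN1CCC(C(=O)OC(C)(C)C)C1=O | intermediate
3 | 1-bromo-3-methylbut-2-ene (prenyl bromide) | CC(C)=CCBr | starting material
4 | tert-butyl (R)-1-methyl-3-(3-methylbut-2-en-1-yl)-2-oxopyrrolidine-3-carboxylate | CC(C)=CC[C@@]1(C(=O)OC(C)(C)C)CCN(C)C1=O | intermediate
5 | trimethylsilyl (R)-1-methyl-3-(3-methylbut-2-en-1-yl)-2-oxopyrrolidine-3-carboxylate | CC(C)=CC[C@@]1(C(=O)O[Si](C)(C)C)CCN(C)C1=O | intermediate (not isolated)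
6 | (R)-1-methyl-3-(3-methylbut-2-en-1-yl)-2-oxopyrrolidine-3-carboxylic acid | CC(C)=CC[C@@]1(C(=O)O)CCN(C)C1=O | intermediate
7 | (R)-1-methyl-3-(3-methylbut-2-en-1-yl)-2-oxopyrrolidine-3-carbonyl chloride | CC(C)=CC[C@@]1(C(=O)Cl)CCN(C)C1=O | intermediate (not isolated)
8 | (S)-1-methyl-3-(3-methylbut-2-en-1-yl)-2-oxopyrrolidine-3-carbaldehyde | CC(C)=CC[C@@]1(C=O)CCN(C)C1=O | intermediate
9 | (S)-3-ethynyl-1-methyl-3-(3-methylbut-2-en-1-yl)pyrrolidin-2-one | CC(C)=CC[C@@]1(C#C)CCN(C)C1=O | intermediate
10 | 2-methylbut-3-yn-2-ol | CC(C)(O)C#C | starting material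
11 | triethyl[(2-methylbut-3-yn-2-yl)oxy]silane | CC(C)(C#C)O[Si](CC)(CC)CC | intermediate
12 | 6-chloropyridazin-3-amine | Nc1ccc(Cl)nn1 | starting material
13 | 6-[3-methyl-3-(triethylsilyloxy)but-1-yn-1-yl]pyridazin-3-amine | Nc1ccc(C#CC(C)(C)O[Si](CC)(CC)CC)nn1 | intermediate
14 | 4-bromo-6-[3-methyl-3-(triethylsilyloxy)but-1-yn-1-yl]pyridazin-3-amine | Nc1nnc(C#CC(C)(C)O[Si](CC)(CC)CC)cc1Br | intermediate
15 | (S)-O-triflyl iminium triflate of lactam 9 (2-triflyloxy-1-pyrrolinium salt) | CC(C)=CC[C@@]1(C#C)CC[N+](C)=C1OS(=O)(=O)C(F)(F)F.[O-]S(=O)(=O)C(F)(F)F | intermediate (not isolated)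
16 | (S)-N-{4-bromo-6-[3-methyl-3-(triethylsilyloxy)but-1-yn-1-yl]pyridazin-3-yl}-3-ethynyl-1-methyl-3-(3-methylbut-2-en-1-yl)pyrrolidin-2-imine (C=N geometry not fixed) | CC(C)=CC[C@@]1(C#C)CCN(C)C1=Nc1nnc(C#CC(C)(C)O[Si](CC)(CC)CC)cc1Br | intermediate
17 | lithium ynolate of 16 (C3–C≡C–OLi) | CC(C)=CC[C@@]1(C#C[O-])CCN(C)C1=Nc1nnc(C#CC(C)(C)O[Si](CC)(CC)CC)cc1Br.[Li+] | intermediate (not isolated)
18 | (S)-N-{4-bromo-6-[3-methyl-3-(triethylsilyloxy)but-1-yn-1-yl]pyridazin-3-yl}-1-methyl-3-(3-methylbut-2-en-1-yl)-3-[(triisopropylsilyloxy)ethynyl]pyrrolidin-2-imine | CC(C)=CC[C@@]1(C#CO[Si](C(C)C)(C(C)C)C(C)C)CCN(C)C1=Nc1nnc(C#CC(C)(C)O[Si](CC)(CC)CC)cc1Br | intermediate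
19 | 2,3-diazabicyclo[2.2.2]octatriene cycloadduct of 18 (C3a is S; bridgehead configuration not defined, both facial adducts give 20) | CC(C)=CC[C@@]12CCN(C)C1=NC13N=NC(C#CC(C)(C)O[Si](CC)(CC)CC)(C=C1Br)C(O[Si](C(C)C)(C(C)C)C(C)C)=C23 | intermediate (not isolated)
20 | (3aS)-7-bromo-1-methyl-3a-(3-methylbut-2-en-1-yl)-5-[3-methyl-3-(triethylsilyloxy)but-1-yn-1-yl]-4-(triisopropylsilyloxy)-1,2,3,3a-tetrahydropyrrolo[2,3-b]indole | CC(C)=CC[C@@]12CCN(C)C1=Nc1c(Br)cc(C#CC(C)(C)O[Si](CC)(CC)CC)c(O[Si](C(C)C)(C(C)C)C(C)C)c12 | intermediate
21 | (3aS)-7-bromo-5-(3-hydroxy-3-methylbut-1-yn-1-yl)-1-methyl-3a-(3-methylbut-2-en-1-yl)-1,2,3,3a-tetrahydropyrrolo[2,3-b]indol-4-ol | CC(C)=CC[C@@]12CCN(C)C1=Nc1c(Br)cc(C#CC(C)(C)O)c(O)c12 | intermediate (not isolated)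
22 | (3aS)-8,8a-didehydro form of the target (cyclic amidine, furan closed, free carbinol) | CC(C)=CC[C@@]12CCN(C)C1=Nc1c(Br)cc3cc(C(C)(C)O)oc3c12 | intermediate
23 | (3aS,8aS)-7-bromo-1-methyl-3a-(3-methylbut-2-en-1-yl)-1,2,3,3a,8,8a-hexahydropyrrolo[2,3-b]indole fused at C4–C5 to a 2-(2-hydroxypropan-2-yl)furan (O on C4) | CC(C)=CC[C@@]12CCN(C)[C@@H]1Nc1c(Br)cc3cc(C(C)(C)O)oc3c12 | target

## Step count and risks

Total step count: 13. Longest linear sequence: 10 (steps 1–5 and 9–13); the pyridazine branch (steps 6–8) joins at step 9.

Step 11 (key step). The most likely failure is that the cycloaddition is slower than thermal loss of the siloxyalkyne. The silicon can shift from oxygen to carbon to give a silylketene, and the amidine nitrogen feeds electron density into the diazine and raises the barrier. A first lever within the same approach is catalysis by AgNTf2 at room temperature. The fallback changes the 2π partner to one that is thermally robust. Setting out from 16, deprotonation with LiHMDS and trapping with 2-isopropoxy-4,4,5,5-tetramethyl-1,3,2-dioxaborolane would give the alkynyl pinacol boronate F1. Heating F1 in o-dichlorobenzene at 160–180 °C would give, by the same tether-controlled [4+2] addition and loss of N2, the aryl boronate F2. Oxidation with NaBO3·4H2O would give the phenol F3, which under the conditions of step 12 cyclizes and loses its silyl group; the route is rejoined at 22.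

Step 10. The risk is one of chemoselectivity: incomplete metalation of the alkyne by LiHMDS, or attack of the peroxide anion on the brominated diazine (displacement at C4) in competition with oxidation of the acetylide. The fallback puts the oxygen in before the diazine is present. Setting out from 9, metalation with n-BuLi, oxidation with LiOOt-Bu and a quench with phenol would give the homologated phenyl ester F4. Amidine formation with 14 as in step 9 would give F5. Enolization with LiHMDS and O-silylation with i-Pr3SiOTf would give the ketene silyl acetal F6. Heating F6 in toluene would bring about the [4+2] addition to the diazine, loss of N2 and elimination of phenol from the dihydroarene; the route is rejoined at 20.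

Step 9. The likely failure is slow attack of the weakly nucleophilic, ortho-brominated amine on an iminium carbon shielded by the quaternary centre, so that hydrolysis back to 9 or capture through a ring nitrogen wins. The fallback uses sulfur activation. Setting out from 9, thionation with 2,4-bis(4-methoxyphenyl)-1,3,2,4-dithiadiphosphetane 2,4-disulfide in toluene at 80 °C would give the thiolactam F7. S-Methylation with MeOTf would give the methylthio iminium triflate F8. Addition of the lithium amide of 14 (LiHMDS, THF) with loss of methanethiol rejoins the route at 16.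

Step 13. The risk is incomplete hydride addition to the electron-rich amidine and, if the conditions are forced, loss of bromine or opening of the aminal by over-reduction. The fallback activates the amidine by acylation. Setting out from 22, 2,2,2-trichloroethyl chloroformate would acylate N8 to give the N8-acyl amidinium chloride F9. NaBH4 in the same flask would reduce it to the cis-fused N8-carbamate aminal F10. Zinc dust in AcOH/THF would then remove the carbamate; the route is rejoined at 23.

## Further compounds

F1 | step 11 | (S)-alkynyl pinacol boronate derived from 16 (C3–C≡C–Bpin) | CC(C)=CC[C@@]1(C#CB2OC(C)(C)C(C)(C)O2)CCN(C)C1=Nc1nnc(C#CC(C)(C)O[Si](CC)(CC)CC)cc1Br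
F2 | step 11 | (3aS)-4-boryl analogue of 20 (pinacol boronate on C4) | CC(C)=CC[C@@]12CCN(C)C1=Nc1c(Br)cc(C#CC(C)(C)O[Si](CC)(CC)CC)c(B3OC(C)(C)C(C)(C)O3)c12
F3 | step 11 | (3aS)-C4 phenol with the triethylsilyl ether intact | CC(C)=CC[C@@]12CCN(C)C1=Nc1c(Br)cc(C#CC(C)(C)O[Si](CC)(CC)CC)c(O)c12
F4 | step 10 | phenyl (S)-2-[1-methyl-3-(3-methylbut-2-en-1-yl)-2-oxopyrrolidin-3-yl]acetate | CC(C)=CC[C@@]1(CC(=O)Oc2ccccc2)CCN(C)C1=O
F5 | step 10 | amidine from F4 and 14 | CC(C)=CC[C@@]1(CC(=O)Oc2ccccc2)CCN(C)C1=Nc1nnc(C#CC(C)(C)O[Si](CC)(CC)CC)cc1Br
F6 | step 10 | ketene phenyl triisopropylsilyl acetal of F5 | CC(C)=CC[C@@]1(C=C(Oc2ccccc2)O[Si](C(C)C)(C(C)C)C(C)C)CCN(C)C1=Nc1nnc(C#CC(C)(C)O[Si](CC)(CC)CC)cc1Br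
F7 | step 9 | (S)-3-ethynyl-1-methyl-3-(3-methylbut-2-en-1-yl)pyrrolidine-2-thione | CC(C)=CC[C@@]1(C#C)CCN(C)C1=S
F8 | step 9 | (S)-2-(methylthio)-1-pyrrolinium triflate derived from F7 | CC(C)=CC[C@@]1(C#C)CC[N+](C)=C1SC.[O-]S(=O)(=O)C(F)(F)F
F9 | step 13 | N8-(2,2,2-trichloroethoxycarbonyl) amidinium chloride of 22 | CC(C)=CC[C@@]12CC[N+](C)=C1N(C(=O)OCC(Cl)(Cl)Cl)c1c(Br)cc3cc(C(C)(C)O)oc3c12.[Cl-]
F10 | step 13 | N8-(2,2,2-trichloroethoxycarbonyl) derivative of 23 (cis-fused) | CC(C)=CC[C@@]12CCN(C)[C@@H]1N(C(=O)OCC(Cl)(Cl)Cl)c1c(Br)cc3cc(C(C)(C)O)oc3c12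
A1 | alternative 1 | methyl {2-[7-bromo-4,5-furo-fused indol-3-yl]ethyl}carbamate (furan O on indole C4, 2-hydroxypropan-2-yl on the furan) | COC(=O)NCCc1c[nH]c2c(Br)cc3cc(C(C)(C)O)oc3c12
A2 | alternative 1 | N1-methoxycarbonyl analogue of 23 | CC(C)=CC[C@@]12CCN(C(=O)OC)[C@@H]1Nc1c(Br)cc3cc(C(C)(C)O)oc3c12
A3 | alternative 2 | 2-(5-bromo-6-hydrazinylbenzofuran-2-yl)propan-2-ol | NNc1cc2oc(C(C)(C)O)cc2cc1Br
A4 | alternative 2 | 1-methyl-3-(3-methylbut-2-en-1-yl)pyrrolidin-2-ol (racemic) | CC(C)=CCC1CCN(C)C1O
A5 | alternative 3 | methyl (4-methoxybenzyl){[(S)-1-methyl-3-(3-methylbut-2-en-1-yl)-2-oxopyrrolidin-3-yl]ethynyl}carbamate | CC(C)=CC[C@@]1(C#CN(Cc2ccc(OC)cc2)C(=O)OC)CCN(C)C1=O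
A6 | alternative 3 | 7-methyl-7-(triethylsilyloxy)octa-1,3-dien-5-yn-1-one (vinylketene) | O=C=CC=CC#CC(C)(C)O[Si](CC)(CC)CC
A7 | alternative 3 | aminophenol from A5 and A6 (OH on C4, alkynyl on C5, protected N8 on C7a) | CC(C)=CC[C@@]1(c2c(O)c(C#CC(C)(C)O[Si](CC)(CC)CC)ccc2N(Cc2ccc(OC)cc2)C(=O)OC)CCN(C)C1=O
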